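**Retrosynthetic overview**
1. Target ⇐ one acidolysis of its protected form (two tert-butyl esters, one aryl tert-butyl carbonate).
2. (2Z,4Z,6E)-Trienoate ⇐ Z-selective Horner–Wadsworth–Emmons olefination of a (2Z,4E)-6-aryl-6-oxodienal ⇐ rhodium-carbenoid ring-opening of furan by an aryl diazomethyl ketone (furan gives four carbons and the internal Z olefin).
3. Diazoketone ⇐ aryl methyl ketone; (E)-enoate side chain ⇐ hydroformylation–Wittig of a 3-arylbut-1-ene ⇐ ethenolysis.
4. Benzylic stereocentre ⇐ palladium-catalysed asymmetric O-allylation of 2'-hydroxy-5'-methoxyacetophenone with a 1,3-dimethylallyl carbonate, then aromatic Claisen rearrangement with 1,3-chirality transfer.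
5. No ring is formed: the benzene ring is bought and kept, the furan ring is opened.

Assumption: the target is taken as drawn (R at the benzylic carbon; 2Z,4Z,6E in the acyl chain; E in the side chain); the Trost-ligand antipode that gives (S)-4 is written provisionally as (S,S) and must be fixed by chiral HPLC on the first run (the other antipode is equally available).

**Step 1**
Reactants: 1 (E)-pent-3-en-2-ol (racemic)
Product: 2 methyl (E)-pent-3-en-2-yl carbonate (racemic)
Conditions: ClCO2Me, pyridine, CH2Cl2, 0 °C → rt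
Reagents that add atoms: methyl chloroformate COC(=O)Cl
Why: O-acylation of the allylic alcohol by the chloroformate gives the ionisable carbonate needed for palladium allyl chemistry, and no stereocentre has to be controlled because the racemate is wanted.

**Step 2**
Reactants: 3 1-(2-hydroxy-5-methoxyphenyl)ethan-1-one, 2 methyl (E)-pent-3-en-2-yl carbonate (racemic)
Product: 4 1-{5-methoxy-2-[(2S,3E)-pent-3-en-2-yloxy]phenyl}ethan-1-one
Conditions: Pd2(dba)3·CHCl3 (1 mol %), (S,S)-DACH-phenyl Trost ligand (3 mol %), CH2Cl2, rt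
Reagents that add atoms: none
Why: Trost asymmetric allylic alkylation (Tsuji–Trost O-allylation), in which both enantiomers of 2 ionise to the same syn,syn-1,3-dimethylallyl palladium complex and the chiral ligand steers the phenoxide to one of its two enantiotopic termini, setting the (S) ether centre.

**Step 3**
Reactants: 4 1-{5-methoxy-2-[(2S,3E)-pent-3-en-2-yloxy]phenyl}ethan-1-one
Product: 6 1-{2-hydroxy-5-methoxy-3-[(2R,3E)-pent-3-en-2-yl]phenyl}ethan-1-one, via dienone 5 (not isolated)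
Conditions: Eu(fod)3 [europium tris(6,6,7,7,8,8,8-heptafluoro-2,2-dimethyloctane-3,5-dionate)] (10 mol %), CHCl3, 50 °C
Reagents that add atoms: none
Why: Lewis-acid-accelerated aromatic Claisen ([3,3]-sigmatropic) rearrangement through a chair transition state with the ether methyl equatorial delivers the allyl terminus suprafacially to the only free ortho carbon, so the (S) C–O centre becomes the (R) benzylic centre with an E olefin before dienone 5 tautomerises to the phenol.

**Step 4**
Reactants: 6 1-{2-hydroxy-5-methoxy-3-[(2R,3E)-pent-3-en-2-yl]phenyl}ethan-1-one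
Product: 7 1-{3-[(2R)-but-3-en-2-yl]-2-hydroxy-5-methoxyphenyl}ethan-1-one
Conditions: ethylene (5 bar), second-generation Hoveyda–Grubbs catalyst RuCl2(SIMes)(=CH-C6H4-2-OiPr) (5 mol %), CH2Cl2, 40 °C
Reagents that add atoms: ethylene C=C
Why: Ethenolysis (cross-metathesis with ethylene) of the 1,2-disubstituted olefin is driven by excess ethylene and loss of propene and does not touch the allylic stereocentre.

**Step 5**
Reactants: 7 1-{3-[(2R)-but-3-en-2-yl]-2-hydroxy-5-methoxyphenyl}ethan-1-one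
Product: 9 tert-butyl (2E,6R)-6-(3-acetyl-2-hydroxy-5-methoxyphenyl)hept-2-enoate, via aldehyde 8 (not isolated)
Conditions: Rh(acac)(CO)2 (1 mol %), Xantphos (2 mol %), CO/H2 (1:1, 10 bar), toluene, 70 °C; vent; then Ph3P=CHCO2tBu, rt
Reagents that add atoms: carbon monoxide [C-]#[O+]; tert-butyl (triphenylphosphoranylidene)acetate CC(C)(C)OC(=O)C=P(c1ccccc1)(c1ccccc1)c1ccccc1
Why: Linear-selective rhodium hydroformylation of the α-branched terminal olefin with a wide-bite-angle diphosphine is followed in the same pot by an E-selective Wittig reaction of the stabilised ylide with aldehyde 8, to which the aryl ketone is inert, and the stereocentre is not involved.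

**Step 6**
Reactants: 9 tert-butyl (2E,6R)-6-(3-acetyl-2-hydroxy-5-methoxyphenyl)hept-2-enoate
Product: 10 tert-butyl (2E,6R)-6-{3-acetyl-2-[(tert-butoxycarbonyl)oxy]-5-methoxyphenyl}hept-2-enoate
Conditions: Boc2O, DMAP (10 mol %), Et3N, CH2Cl2, rt
Reagents that add atoms: di-tert-butyl dicarbonate CC(C)(C)OC(=O)OC(=O)OC(C)(C)C
Why: DMAP-catalysed O-acylation removes the phenolic O–H that would otherwise insert into the carbenoid of step 9, and the delocalised carbonate oxygen does not form oxonium ylides.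

**Step 7**
Reactants: 10 tert-butyl (2E,6R)-6-{3-acetyl-2-[(tert-butoxycarbonyl)oxy]-5-methoxyphenyl}hept-2-enoate
Product: 12 tert-butyl (2E,6R)-6-{2-[(tert-butoxycarbonyl)oxy]-3-(2-diazoacetyl)-5-methoxyphenyl}hept-2-enoate, via trifluoroacetyl diketone 11 (not isolated)
Conditions: LiN(SiMe3)2, THF, −78 °C; CF3CO2CH2CF3, −78 °C; aq HCl work-up; then MsN3, Et3N, H2O (1 equiv), MeCN, rt
Reagents that add atoms: 2,2,2-trifluoroethyl trifluoroacetate O=C(OCC(F)(F)F)C(F)(F)F (its atoms stay only in 11); methanesulfonyl azide CS(=O)(=O)N=[N+]=[N-]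
Why: Danheiser detrifluoroacetylative diazo transfer (a Regitz-type reaction), in which the kinetic lithium enolate of the methyl ketone is C-trifluoroacetylated at −78 °C, cold enough to outrun O→C migration of the carbonate, and diketone 11 then takes N2 from the sulfonyl azide with loss of the trifluoroacetyl group.

**Step 8**
Reactants: 13 tert-butyl bromoacetate, 14 diphenyl phosphite
Product: 15 tert-butyl (diphenoxyphosphoryl)acetate
Conditions: Et3N, CH2Cl2, 0 °C → rt
Reagents that add atoms: none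
Why: Michaelis–Becker-type P-alkylation of the phosphite by the bromoacetate gives the Ando-type reagent for Z-selective Horner–Wadsworth–Emmons olefination.

**Step 9**
Reactants: 12 tert-butyl (2E,6R)-6-{2-[(tert-butoxycarbonyl)oxy]-3-(2-diazoacetyl)-5-methoxyphenyl}hept-2-enoate, 16 furan, 15 tert-butyl (diphenoxyphosphoryl)acetate
Product: 18 tert-butyl (2Z,4Z,6E)-8-{2-[(tert-butoxycarbonyl)oxy]-3-[(2R,5E)-7-tert-butoxy-7-oxohept-5-en-2-yl]-5-methoxyphenyl}-8-oxoocta-2,4,6-trienoate, via dienal 17 (not isolated)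
Conditions: Rh2(OAc)4 (1 mol %), furan (20 equiv), CH2Cl2, 20 °C, slow addition of 12, dark; evaporate at ≤ 20 °C; then sodium salt of 15 (NaH, THF), −78 → −40 °C
Reagents that add atoms: none
Why: Wenkert furan unravelling, in which the electrophilic rhodium carbenoid from 12 attacks C2 of furan and the adduct opens with loss of aromaticity to the (2Z,4E)-dienal 17 (the Z olefin is the former ring C3–C4 bond, the new enone olefin forms E), and 17 is trapped without isolation by the Ando-type Z-selective Horner–Wadsworth–Emmons reagent to set the third olefin Z.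

**Step 10**
Reactants: 18 tert-butyl (2Z,4Z,6E)-8-{2-[(tert-butoxycarbonyl)oxy]-3-[(2R,5E)-7-tert-butoxy-7-oxohept-5-en-2-yl]-5-methoxyphenyl}-8-oxoocta-2,4,6-trienoate
Product: 19 (2Z,4Z,6E)-8-{3-[(2R,5E)-6-carboxyhex-5-en-2-yl]-2-hydroxy-5-methoxyphenyl}-8-oxoocta-2,4,6-trienoic acid
Conditions: CF3CO2H/CH2Cl2 (1:4), 0 °C, 1 h, dark, N2 sweep; cold evaporation, reversed-phase chromatography
Reagents that add atoms: none
Why: Acidolysis (E1 loss of 2-methylpropene) cleaves both tert-butyl esters and the aryl tert-butyl carbonate, which then loses CO2, under cold, brief, non-nucleophilic conditions that leave the olefin geometries and the stereocentre untouched.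

**Compound list**
1 | (E)-pent-3-en-2-ol (racemic) | C/C=C/C(C)O | starting material
2 | methyl (E)-pent-3-en-2-yl carbonate (racemic) | C/C=C/C(C)OC(=O)OC | intermediate
3 | 1-(2-hydroxy-5-methoxyphenyl)ethan-1-one | CC(=O)c1cc(OC)ccc1O | starting material
4 | 1-{5-methoxy-2-[(2S,3E)-pent-3-en-2-yloxy]phenyl}ethan-1-one | CC(=O)c1cc(OC)ccc1O[C@@H](C)/C=C/C | intermediate
5 | (6R)-2-acetyl-4-methoxy-6-[(2R,3E)-pent-3-en-2-yl]cyclohexa-2,4-dien-1-one | CC(=O)C1=CC(OC)=C[C@@H]([C@H](C)/C=C/C)C1=O | intermediate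
6 | 1-{2-hydroxy-5-methoxy-3-[(2R,3E)-pent-3-en-2-yl]phenyl}ethan-1-one | CC(=O)c1cc(OC)cc([C@H](C)/C=C/C)c1O | intermediate
7 | 1-{3-[(2R)-but-3-en-2-yl]-2-hydroxy-5-methoxyphenyl}ethan-1-one | CC(=O)c1cc(OC)cc([C@H](C)C=C)c1O | intermediate
8 | (4R)-4-(3-acetyl-2-hydroxy-5-methoxyphenyl)pentanal | CC(=O)c1cc(OC)cc([C@H](C)CCC=O)c1O | intermediate
9 | tert-butyl (2E,6R)-6-(3-acetyl-2-hydroxy-5-methoxyphenyl)hept-2-enoate | CC(=O)c1cc(OC)cc([C@H](C)CC/C=C/C(=O)OC(C)(C)C)c1O | intermediate
10 | tert-butyl (2E,6R)-6-{3-acetyl-2-[(tert-butoxycarbonyl)oxy]-5-methoxyphenyl}hept-2-enoate | CC(=O)c1cc(OC)cc([C@H](C)CC/C=C/C(=O)OC(C)(C)C)c1OC(=O)OC(C)(C)C | intermediate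
11 | tert-butyl (2E,6R)-6-{2-[(tert-butoxycarbonyl)oxy]-5-methoxy-3-(4,4,4-trifluoro-3-oxobutanoyl)phenyl}hept-2-enoate | O=C(CC(=O)C(F)(F)F)c1cc(OC)cc([C@H](C)CC/C=C/C(=O)OC(C)(C)C)c1OC(=O)OC(C)(C)C | intermediate
12 | tert-butyl (2E,6R)-6-{2-[(tert-butoxycarbonyl)oxy]-3-(2-diazoacetyl)-5-methoxyphenyl}hept-2-enoate | [N-]=[N+]=CC(=O)c1cc(OC)cc([C@H](C)CC/C=C/C(=O)OC(C)(C)C)c1OC(=O)OC(C)(C)C | intermediate
13 | tert-butyl bromoacetate | CC(C)(C)OC(=O)CBr | starting material
14 | diphenyl phosphite | O=[PH](Oc1ccccc1)Oc1ccccc1 | starting material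
15 | tert-butyl (diphenoxyphosphoryl)acetate | CC(C)(C)OC(=O)CP(=O)(Oc1ccccc1)Oc1ccccc1 | intermediate
16 | furan | c1ccoc1 | starting material
17 | tert-butyl (2E,6R)-6-{2-[(tert-butoxycarbonyl)oxy]-5-methoxy-3-[(2E,4Z)-6-oxohexa-2,4-dienoyl]phenyl}hept-2-enoate | O=C/C=C\C=C\C(=O)c1cc(OC)cc([C@H](C)CC/C=C/C(=O)OC(C)(C)C)c1OC(=O)OC(C)(C)C | intermediate
18 | tert-butyl (2Z,4Z,6E)-8-{2-[(tert-butoxycarbonyl)oxy]-3-[(2R,5E)-7-tert-butoxy-7-oxohept-5-en-2-yl]-5-methoxyphenyl}-8-oxoocta-2,4,6-trienoate | COc1cc(C(=O)/C=C/C=C\C=C/C(=O)OC(C)(C)C)c(OC(=O)OC(C)(C)C)c([C@H](C)CC/C=C/C(=O)OC(C)(C)C)c1 | intermediate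
19 | (2Z,4Z,6E)-8-{3-[(2R,5E)-6-carboxyhex-5-en-2-yl]-2-hydroxy-5-methoxyphenyl}-8-oxoocta-2,4,6-trienoic acid | COc1cc(C(=O)/C=C/C=C\C=C/C(=O)O)c(O)c([C@H](C)CC/C=C/C(=O)O)c1 | target

**Step count and risk**
Total steps: 10. Longest linear sequence: 9 (steps 1–7, 9, 10); step 8 is a one-step side branch.

The three steps most likely to fail:

First, the furan ring-opening and olefination (step 9). The carbenoid may give stable cyclopropane adducts or an E/Z mixture at the new enone olefin, and the Z-enal 17 isomerises easily. The fallback builds the same dienal by aldol condensation instead of carbene transfer and sets out from 10. Furan 16 is oxidised with dimethyldioxirane (acetone, −20 °C) to (2Z)-but-2-enedial F1. The lithium enolate of 10 (LiN(SiMe3)2, THF, −78 °C) is added to an excess of F1 to give the β-hydroxy ketone F2. MsCl/Et3N (−20 °C) then eliminates to the E enone, and the route comes back at 17, which is olefinated with 15 as written.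

Second, the diazo transfer (step 7). The enolate next to the aryl carbonate can undergo O→C acyl migration, and the activated diketone can be lost on work-up. The fallback avoids any enolate and protects the phenol last; it sets out from 9. Heating 9 with N,N-dimethylformamide dimethyl acetal (toluene, 90 °C) gives the enaminone F3. p-Toluenesulfonyl azide (MeCN, rt) converts F3 by cycloaddition and fragmentation into the hydroxy diazoketone F4. Boc2O/DMAP then brings the route back at 12.

Third, the final acidolysis (step 10). The (2Z,4Z)-dienoic acid beside the enone can isomerise or lactonise in acid. The fallback replaces all three acid-labile groups by allyl groups that are removed at neutral pH; it sets out from 7.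
- Hydroformylation as in step 5 gives 8, and a Wittig reaction with allyl (triphenylphosphoranylidene)acetate gives the allyl enoate F5.
- Allyl chloroformate/pyridine gives the allyl carbonate F6.
- The diazo transfer of step 7 passes through the trifluoroacetyl diketone F7 to the diazoketone F8.
- Allyl bromoacetate and 14 (Et3N) give the allyl phosphonate F9.
- Furan unravelling and olefination as in step 9 give the dienal F10 and then the tris-allyl triene F11.
- Pd(PPh3)4 (5 mol %) with N-methylaniline (THF, 0 °C) transfers the three allyl groups to the amine, the aryl carbonate loses CO2, and the route comes back at 19.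

**Further compounds**
F1 | step 9 | (2Z)-but-2-enedial | O=C/C=C\C=O
F2 | step 9 | tert-butyl (2E,6R)-6-{2-[(tert-butoxycarbonyl)oxy]-3-[(4Z)-3-hydroxy-6-oxohex-4-enoyl]-5-methoxyphenyl}hept-2-enoate (both carbinol epimers) | O=C/C=C\C(O)CC(=O)c1cc(OC)cc([C@H](C)CC/C=C/C(=O)OC(C)(C)C)c1OC(=O)OC(C)(C)C
F3 | step 7 | tert-butyl (2E,6R)-6-{3-[(2E)-3-(dimethylamino)prop-2-enoyl]-2-hydroxy-5-methoxyphenyl}hept-2-enoate | CN(C)/C=C/C(=O)c1cc(OC)cc([C@H](C)CC/C=C/C(=O)OC(C)(C)C)c1O
F4 | step 7 | tert-butyl (2E,6R)-6-[3-(2-diazoacetyl)-2-hydroxy-5-methoxyphenyl]hept-2-enoate | [N-]=[N+]=CC(=O)c1cc(OC)cc([C@H](C)CC/C=C/C(=O)OC(C)(C)C)c1O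
F5 | step 10 | prop-2-en-1-yl (2E,6R)-6-(3-acetyl-2-hydroxy-5-methoxyphenyl)hept-2-enoate | CC(=O)c1cc(OC)cc([C@H](C)CC/C=C/C(=O)OCC=C)c1O
F6 | step 10 | prop-2-en-1-yl (2E,6R)-6-(3-acetyl-5-methoxy-2-{[(prop-2-en-1-yloxy)carbonyl]oxy}phenyl)hept-2-enoate | CC(=O)c1cc(OC)cc([C@H](C)CC/C=C/C(=O)OCC=C)c1OC(=O)OCC=C
F7 | step 10 | prop-2-en-1-yl (2E,6R)-6-[5-methoxy-2-{[(prop-2-en-1-yloxy)carbonyl]oxy}-3-(4,4,4-trifluoro-3-oxobutanoyl)phenyl]hept-2-enoate | O=C(CC(=O)C(F)(F)F)c1cc(OC)cc([C@H](C)CC/C=C/C(=O)OCC=C)c1OC(=O)OCC=C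
F8 | step 10 | prop-2-en-1-yl (2E,6R)-6-[3-(2-diazoacetyl)-5-methoxy-2-{[(prop-2-en-1-yloxy)carbonyl]oxy}phenyl]hept-2-enoate | [N-]=[N+]=CC(=O)c1cc(OC)cc([C@H](C)CC/C=C/C(=O)OCC=C)c1OC(=O)OCC=C
F9 | step 10 | prop-2-en-1-yl (diphenoxyphosphoryl)acetate | C=CCOC(=O)CP(=O)(Oc1ccccc1)Oc1ccccc1
F10 | step 10 | prop-2-en-1-yl (2E,6R)-6-[5-methoxy-3-[(2E,4Z)-6-oxohexa-2,4-dienoyl]-2-{[(prop-2-en-1-yloxy)carbonyl]oxy}phenyl]hept-2-enoate | O=C/C=C\C=C\C(=O)c1cc(OC)cc([C@H](C)CC/C=C/C(=O)OCC=C)c1OC(=O)OCC=C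
F11 | step 10 | prop-2-en-1-yl (2Z,4Z,6E)-8-[5-methoxy-3-[(2R,5E)-7-oxo-7-(prop-2-en-1-yloxy)hept-5-en-2-yl]-2-{[(prop-2-en-1-yloxy)carbonyl]oxy}phenyl]-8-oxoocta-2,4,6-trienoate | COc1cc(C(=O)/C=C/C=C\C=C/C(=O)OCC=C)c(OC(=O)OCC=C)c([C@H](C)CC/C=C/C(=O)OCC=C)c1
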